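**Retrosynthetic overview**
- Both tropolone rings are made last and together. Each comes from a six-membered spiro-epoxy-cyclohexa-2,4-dienone, in which a cobalt-generated primary radical forms the new CH2–C(Me) ring bond (3-exo attack, 1,2-vinyl shift, 6→7). The step is a net isomerisation.
- The bis(spiro-epoxydienone) comes from Adler–Becker oxidation of a bis(salicyl alcohol), which comes from a bis(chroman-6-carboxylate).
- Both dihydropyrans come from a one-pot double 9-BBN hydroboration / intramolecular B-alkyl Suzuki closure (C4–C4a bond, sets C3-Me). This follows a double Mitsunobu etherification (C2–O, inversion) of a C11 tetraene-diol with bromo-orsellinate.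
- The C11 diol comes from trans-hydroalumination of a diyne-diol, made by two catalytic asymmetric alkynylations (acrolein, methacrolein) on a butadiyne linchpin.
- Ring order: two benzene rings (acetoacetate self-condensation), then two pyrans, then two tropolones.

Assumptions: the two O-tautomers of each tropolone interconvert fast and count as one compound; the spiro carbons of 17 form as a mixture and are erased in step 12; (R,R)-ProPhenol is taken as the antipode that directs Re-face attack on enals, and the commercial antipode is used if the sense is opposite.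

**Step 1**
Reactants: 1 methyl acetoacetate (2 equiv)
Product: 3 methyl orsellinate, via methyl 3,5,7-trioxooctanoate 2 (not isolated)
Conditions: NaH (1.0 equiv), n-BuLi (0.5 equiv), THF, 0 °C → reflux; aq HCl
Reagents that add atoms: none
Why: Biomimetic polyketide condensation: Claisen acylation of the acetoacetate dianion (γ-carbon) by a second ester, then intramolecular aldol, dehydration and aromatisation give the resorcylate; no stereocentre is formed.

**Step 2**
Reactants: 3 methyl orsellinate
Product: 4 methyl 5-bromo-2,4-dihydroxy-6-methylbenzoate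
Conditions: NBS (1.0 equiv), MeCN, −20 → 0 °C
Reagents that add atoms: N-bromosuccinimide, O=C1CCC(=O)N1Br
Why: Electrophilic aromatic bromination goes para to the chelated 2-OH and ortho to the free 4-OH (C5), the site at which orsellinates are halogenated; any 3-bromo isomer is separable and cannot cyclise later.

**Step 3**
Reactants: 5 1,4-bis(trimethylsilyl)buta-1,3-diyne
Product: 6 buta-1,3-diyn-1-yl(trimethyl)silane
Conditions: MeLi·LiBr (1.0 equiv), Et2O, 0 °C → rt; H2O; kept as a dried toluene solution
Reagents that add atoms: none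
Why: Selective mono-desilylation by methyl attack at silicon stops after one TMS because the resulting diynide is deactivated, and protonation gives the terminal diyne.

**Step 4**
Reactants: 6 buta-1,3-diyn-1-yl(trimethyl)silane; 7 acrolein
Product: 8 (3S)-7-(trimethylsilyl)hept-1-ene-4,6-diyn-3-ol
Conditions: Me2Zn, (R,R)-ProPhenol (20 mol %), Ph3P=O (40 mol %), PhMe, 4 °C; aq NH4Cl
Reagents that add atoms: none
Why: In this catalytic asymmetric alkynylation (dinuclear zinc–ProPhenol), for which enals and 1,3-diynes are good partners, Re-face delivery of the diynyl group sets the S carbinol that becomes C2' after inversion.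

**Step 5**
Reactants: 8 (3S)-7-(trimethylsilyl)hept-1-ene-4,6-diyn-3-ol
Product: 9 (3S)-hept-1-ene-4,6-diyn-3-ol
Conditions: K2CO3 (cat.), MeOH, 0 °C; used at once
Reagents that add atoms: none
Why: Base-catalysed methanolysis of the alkynyl–Si bond leaves the carbinol centre untouched.

**Step 6**
Reactants: 9 (3S)-hept-1-ene-4,6-diyn-3-ol; 10 methacrolein (3 equiv)
Product: 11 (3S,8S)-2-methyldeca-1,9-diene-4,6-diyne-3,8-diol
Conditions: Me2Zn (4 equiv), (R,R)-ProPhenol (20 mol %), Ph3P=O (40 mol %), PhMe, 4 °C; aq NH4Cl
Reagents that add atoms: none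
Why: The second catalyst-controlled asymmetric alkynylation (Re face, S carbinol) is not influenced by the remote first centre, and the minor enantiomer from each addition ends up in a separable diastereomer (Horeau amplification).

**Step 7**
Reactants: 11 (3S,8S)-2-methyldeca-1,9-diene-4,6-diyne-3,8-diol
Product: 12 (3R,4E,6E,8S)-2-methyldeca-1,4,6,9-tetraene-3,8-diol
Conditions: LiAlH4, THF, 0 → 45 °C; Fieser work-up
Reagents that add atoms: none
Why: Alkoxide-directed trans-hydroalumination of both propargylic alkynes followed by protonolysis gives the E,E-diene, the isolated vinyl groups are inert, and the geometry at both carbinols is unchanged (the C3 descriptor changes only by CIP ranking).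

**Step 8**
Reactants: 12 (3R,4E,6E,8S)-2-methyldeca-1,4,6,9-tetraene-3,8-diol; 4 methyl 5-bromo-2,4-dihydroxy-6-methylbenzoate (2.3 equiv)
Product: 13 bis(aryl ether) with (3S,8R) configuration
Conditions: PPh3, DIAD, PhMe, −10 °C → rt
Reagents that add atoms: none
Why: In this twofold Mitsunobu etherification only the acidic, non-chelated 4-OH reacts, and SN2 displacement inverts both carbinols to the final C2 and C2' configurations.

**Step 9**
Reactants: 13 bis(aryl ether)
Product: 15 bis-chroman diester (2R,3R,2'R), via bis(B-alkyl-9-BBN) adduct 14 (not isolated)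
Conditions: 9-BBN-H (4.6 equiv), THF, 0 °C → rt; then SPhos Pd G3 (10 mol %), aq K3PO4, THF–DMF, 60 °C, 0.01 M
Reagents that add atoms: none
Why: 9-BBN hydroborates only the terminal vinyl and isopropenyl groups, its anti-selective 1,2-induction on the 2-methylallylic ether (Still–Barrish/Houk model) sets C3 (R) trans to C2, and the intramolecular B-alkyl Suzuki–Miyaura coupling closes both six-membered rings through C–C bonds only, so the C–O centres are untouched.

**Step 10**
Reactants: 15 bis-chroman diester
Product: 16 bis(salicyl alcohol)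
Conditions: LiAlH4, THF, −10 → 10 °C; Fieser work-up
Reagents that add atoms: none
Why: Hydride reduction of the two salicylate esters is kept cold so that the aluminates do not collapse to o-quinone methides and over-reduce, and the diene, ethers and stereocentres are inert.

**Step 11**
Reactants: 16 bis(salicyl alcohol)
Product: 17 bis(spiro-epoxy-cyclohexa-2,4-dienone)
Conditions: NaIO4 (2.4 equiv), MeCN–H2O (pH 7), 0 °C, dark; used at once
Reagents that add atoms: none
Why: In the Adler–Becker oxidation the aryl periodate is displaced at the ortho carbon by the molecule's own CH2OH oxygen, and the tetrasubstituted C4a=C5 bond blocks the usual Diels–Alder dimerisation.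

**Step 12**
Reactants: 17 bis(spiro-epoxy-cyclohexa-2,4-dienone)
Product: 18 target CNP0332980.1
Conditions: vitamin B12 (20 mol %, pre-reduced to Co(I) with Zn/NH4Cl and filtered), MeOH–MeCN 1:1 (5 mM), 525 nm LEDs, 20 °C, Ar
Reagents that add atoms: none
Why: Proposed new method: Co(I) opens each 1,1-disubstituted epoxide at its CH2 (known Co(I) regiochemistry, opposite to Ti(III)), green light, which the dienone does not absorb, homolyses the β-hydroxyalkyl–Co bond, the nucleophilic primary radical adds 3-exo to the adjacent electrophilic dienone carbon C5 to give an oxygen-delocalised cyclopropylcarbinyl radical (1,2-vinyl shifts run about 100 times faster than the competing 1,2-acyl shift onto C7), the old C5–C6 bond cleaves to a captodative α-hydroxy-α-acyl radical in a seven-membered ring, and Co(II) abstracts H from the new CH2 to give the aromatic tropolone while Co–H ionises back to Co(I) and H+, so both rings expand in one catalytic isomerisation; the closest known reaction types are B12-catalysed epoxide-to-allylic-alcohol isomerisation, cobaloxime alkyl-Heck catalysis, Dowd–Beckwith ring expansion, stannane-mediated expansion of halomethyl-cyclohexadienones to tropones and the radical ring expansion proposed for fungal tropolone biosynthesis; C2, C3 and C2' are remote and untouched and the spiro centres vanish.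

**Compound list**
1 | methyl acetoacetate | CC(=O)CC(=O)OC | starting material
2 | methyl 3,5,7-trioxooctanoate (not isolated) | CC(=O)CC(=O)CC(=O)CC(=O)OC | intermediate
3 | methyl orsellinate (methyl 2,4-dihydroxy-6-methylbenzoate) | COC(=O)c1c(C)cc(O)cc1O | intermediate
4 | methyl 5-bromo-2,4-dihydroxy-6-methylbenzoate | COC(=O)c1c(C)c(Br)c(O)cc1O | intermediate
5 | 1,4-bis(trimethylsilyl)buta-1,3-diyne (C4 diyne with two TMS protecting groups) | C[Si](C)(C)C#CC#C[Si](C)(C)C | starting material
6 | buta-1,3-diyn-1-yl(trimethyl)silane | C#CC#C[Si](C)(C)C | intermediate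
7 | acrolein | C=CC=O | starting material
8 | (3S)-7-(trimethylsilyl)hept-1-ene-4,6-diyn-3-ol | C[Si](C)(C)C#CC#C[C@@H](O)C=C | intermediate
9 | (3S)-hept-1-ene-4,6-diyn-3-ol | C#CC#C[C@@H](O)C=C | intermediate
10 | methacrolein | C=C(C)C=O | starting material
11 | (3S,8S)-2-methyldeca-1,9-diene-4,6-diyne-3,8-diol | C=C(C)[C@H](O)C#CC#C[C@@H](O)C=C | intermediate
12 | (3R,4E,6E,8S)-2-methyldeca-1,4,6,9-tetraene-3,8-diol | C=C(C)[C@H](O)/C=C/C=C/[C@@H](O)C=C | intermediate
13 | dimethyl 4,4'-[(3S,4E,6E,8R)-2-methyldeca-1,4,6,9-tetraene-3,8-diylbis(oxy)]bis(5-bromo-2-hydroxy-6-methylbenzoate) | C=C(C)[C@@H](Oc1cc(O)c(C(=O)OC)c(C)c1Br)/C=C/C=C/[C@H](Oc1cc(O)c(C(=O)OC)c(C)c1Br)C=C | intermediate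
14 | bis(B-alkyl-9-BBN) adduct of 13, phenols as O-9-BBN borinates, new methyl-bearing centre R (not isolated) | C[C@H](CB1C2CCCC1CCC2)[C@@H](Oc1cc(OB2C3CCCC2CCC3)c(C(=O)OC)c(C)c1Br)/C=C/C=C/[C@H](Oc1cc(OB2C3CCCC2CCC3)c(C(=O)OC)c(C)c1Br)CCB1C2CCCC1CCC2 | intermediate
15 | methyl (2R,3R)-7-hydroxy-2-{(1E,3E)-4-[(2R)-7-hydroxy-6-(methoxycarbonyl)-5-methylchroman-2-yl]buta-1,3-dien-1-yl}-3,5-dimethylchroman-6-carboxylate | COC(=O)c1c(O)cc2c(c1C)C[C@@H](C)[C@H](/C=C/C=C/[C@H]1CCc3c(C)c(C(=O)OC)c(O)cc3O1)O2 | intermediate
16 | (2R,3R)-6-(hydroxymethyl)-2-{(1E,3E)-4-[(2R)-7-hydroxy-6-(hydroxymethyl)-5-methylchroman-2-yl]buta-1,3-dien-1-yl}-3,5-dimethylchroman-7-ol | OCc1c(O)cc2c(c1C)C[C@@H](C)[C@H](/C=C/C=C/[C@H]1CCc3c(C)c(CO)c(O)cc3O1)O2 | intermediate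
17 | bis(3,4-dihydrospiro[chromene-6,2'-oxiran]-7(2H)-one) with (2R,3R) and (2R) pyran centres, E,E-diene link, spiro centres as a mixture | CC1=C2C[C@@H](C)[C@H](/C=C/C=C/[C@H]3CCC4=C(C)C5(CO5)C(=O)C=C4O3)OC2=CC(=O)C16CO6 | intermediate
18 | CNP0332980.1, bis(dihydropyrano-tropolone), (2R,3R) and (2'R), E,E-diene | Cc1cc(=O)c(O)cc2c1C[C@@H](C)[C@H](/C=C/C=C/[C@H]1CCc3c(C)cc(=O)c(O)cc3O1)O2 | target

**Totals**
- Total step count: 12.
- Longest linear sequence: 10 steps (5 → 18). The arene branch (1 → 4) is 2 steps.

**Three steps most likely to fail**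

Step 12 (twofold cobalt-mediated radical ring expansion). The risks are single-electron re-aromatisation of 17 back to 16, β-hydroxide loss from the alkyl-cobalt species, and slow turnover. The fallback sets out from 17 and returns at 18. It separates radical generation from the final oxidation. Both epoxides are opened at CH2 with LiI/AcOH (MeCN, −20 °C) to give the bis(iodohydrin) F1. The same 3-exo / 1,2-vinyl shift is then run as a reductive silane chain ((TMS)3SiH, Et3B/air, toluene, 0 °C), in which the ring-expanded radical is quenched by hydrogen transfer to give the bis(2-hydroxycyclohepta-4,6-dienone) acyloin F2. Finally the two acyloins are dehydrogenated with Cu(OAc)2 in MeOH under air to give the tropolones of 18.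

Step 8 (double Mitsunobu at bis-allylic carbinols). The risks are SN2' attack at the terminal CH2 and ionisation with loss of ee. The fallback sets out from 12 and 4 and returns at 15. It makes the C–C bonds first and the C–O bonds last, so that SN2' would need an eight-membered ring. Diol 12 is silylated (TBSCl, imidazole) to the bis(TBS ether) F3. Rh(PPh3)3Cl-catalysed hydroboration with catecholborane is syn-selective on 2-methylallylic silyl ethers, and pinacol exchange gives the bis(pinacol boronate) F4, with Me syn to OTBS. Suzuki coupling with 4 (Pd/RuPhos, K3PO4, toluene–H2O) gives the bis(aryl) bis(TBS ether) F5, and TBAF gives the tetraol F6. A double intramolecular Mitsunobu reaction (PPh3, DIAD) inverts both carbinols, which turns the syn pair into the trans-2,3 pair and delivers 15.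

Step 9 (hydroboration / intramolecular Suzuki). The risks are Pd(0) ionisation of the dienylic aryl ether, 1,3-elimination of the γ-aryloxy borate under base, the di-ortho-substituted aryl bromide, and a modest dr. The fallback sets out from 13 and returns at 15. It replaces boron-to-palladium transfer under base by radical capture at nickel. Compound 13 is hydroborated to 14 as before but then oxidised (NaBO3·4H2O) to the bis(primary alcohol) F7, at which stage diastereomers can be separated. An Appel reaction (I2, PPh3, imidazole) gives the bis(primary iodide) F8. A base-free intramolecular reductive cross-electrophile coupling (NiBr2·glyme, dtbbpy, Zn, NaI, DMA, rt, high dilution) joins each alkyl radical to its aryl bromide to give 15.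

**Further compounds**
F1 | step 12 | bis(iodohydrin) of 17 (6-hydroxy-6-iodomethyl dienones) | CC1=C2C[C@@H](C)[C@H](/C=C/C=C/[C@H]3CCC4=C(C)C(O)(CI)C(=O)C=C4O3)OC2=CC(=O)C1(O)CI
F2 | step 12 | bis(2-hydroxycyclohepta-4,6-dienone) acyloin | CC1=C2C[C@@H](C)[C@H](/C=C/C=C/[C@H]3CCC4=C(C)CC(O)C(=O)C=C4O3)OC2=CC(=O)C(O)C1
F3 | step 8 | bis(TBS ether) of 12 | C=C(C)[C@H](O[Si](C)(C)C(C)(C)C)/C=C/C=C/[C@@H](O[Si](C)(C)C(C)(C)C)C=C
F4 | step 8 | bis(pinacol boronate), Me syn to OTBS | C[C@H](CB1OC(C)(C)C(C)(C)O1)[C@H](O[Si](C)(C)C(C)(C)C)/C=C/C=C/[C@@H](O[Si](C)(C)C(C)(C)C)CCB1OC(C)(C)C(C)(C)O1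
F5 | step 8 | bis(aryl) bis(TBS ether) | C[C@H](Cc1c(O)cc(O)c(C(=O)OC)c1C)[C@H](O[Si](C)(C)C(C)(C)C)/C=C/C=C/[C@@H](O[Si](C)(C)C(C)(C)C)CCc1c(O)cc(O)c(C(=O)OC)c1C
F6 | step 8 | tetraol (two dienylic carbinols, free resorcinols) | C[C@H](Cc1c(O)cc(O)c(C(=O)OC)c1C)[C@H](O)/C=C/C=C/[C@@H](O)CCc1c(O)cc(O)c(C(=O)OC)c1C
F7 | step 9 | bis(primary alcohol) from 13 | C[C@H](CO)[C@@H](Oc1cc(O)c(C(=O)OC)c(C)c1Br)/C=C/C=C/[C@H](Oc1cc(O)c(C(=O)OC)c(C)c1Br)CCO
F8 | step 9 | bis(primary iodide) | C[C@H](CI)[C@@H](Oc1cc(O)c(C(=O)OC)c(C)c1Br)/C=C/C=C/[C@H](Oc1cc(O)c(C(=O)OC)c(C)c1Br)CCI
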